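**Retrosynthetic overview**

- Target 25 comes from hydrogenolysis of hexabenzyl ether 24, which comes from acylation of flavan-3-ol 22 with acid 23, which comes from deallylation of 20.
- Ring C is the only ring made, since rings A and B are bought as 5-bromoresorcinol and 5-bromo-1,2,3-trimethoxybenzene. It is closed last at O1–C8a by CuI-catalysed aryl ether formation from bromo alcohol 19, with C2 untouched.
- The strategy rests on C2 and C3 of ring C: two neighbouring CH–O carbons between C4 (benzylic to ring A) and C1' of ring B. Each is inserted from dichloromethane as a one-carbon unit into a C–B bond of an (S,S)-1,2-dicyclohexylethane-1,2-diol boronic ester: C4–B gives C3 (capped with allyloxide), C3–B gives C2 (capped with the ring B Grignard reagent), and C2–B then becomes C2–O.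
- O3 is carried as an allyl ether, removed by isomerisation and hydrolysis, because DDQ cleavage of a 4-methoxybenzyl ether would compete with hydride abstraction at C4 of the benzylated flavan.

Key step: step 13

Assumption: the diol director is taken to act in its established sense (an (R,R)-1,2-diol boronic ester gives the (alpha-S)-chloride, ranking Cl > C > B), so the (S,S)-diol 8 is the one leading to (2R,3R); this can be checked at 22, the penta-O-benzyl ether of (–)-epigallocatechin.

**Route**

Step 1
Reactants: 1 5-bromobenzene-1,3-diol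
Product: 2 aryl bromide 1-bromo-3,5-bis(benzyloxy)benzene
Conditions: BnBr, K2CO3, DMF, 60 °C
Reagents that add atoms: benzyl bromide BrCc1ccccc1
Why: Williamson etherification of both phenoxides with benzyl bromide under carbonate base is reliable and the aryl bromide is inert to it.

Step 2
Reactants: 2 1-bromo-3,5-bis(benzyloxy)benzene
Product: 3 aldehyde 2-bromo-4,6-bis(benzyloxy)benzaldehyde
Conditions: POCl3, DMF, 0 → 80 °C; then aq. NaOAc
Reagents that add atoms: N,N-dimethylformamide CN(C)C=O; water O
Why: Vilsmeier–Haack formylation should attack the position para to one benzyloxy group and ortho to the other (next to bromine) in preference to the more crowded site between the two ethers, and the minor 4-bromo-2,6-bis(benzyloxy) isomer would be removed by crystallisation.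

Step 3
Reactants: 3 2-bromo-4,6-bis(benzyloxy)benzaldehyde
Product: 4 benzylic alcohol [2-bromo-4,6-bis(benzyloxy)phenyl]methanol
Conditions: NaBH4, THF/MeOH, 0 °C
Reagents that add atoms: none
Why: Borohydride reduction of the aryl aldehyde is chemoselective and leaves the aryl bromide and the benzyl ethers untouched.

Step 4
Reactants: 4 [2-bromo-4,6-bis(benzyloxy)phenyl]methanol
Product: 5 benzylic bromide 1,5-bis(benzyloxy)-3-bromo-2-(bromomethyl)benzene
Conditions: PBr3, CH2Cl2, 0 °C; used crude at once
Reagents that add atoms: phosphorus tribromide BrP(Br)Br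
Why: Bromination of the electron-rich benzylic alcohol through its bromophosphite is fast at 0 °C, and the labile bromide is carried forward without storage.

Step 5
Reactants: 5 1,5-bis(benzyloxy)-3-bromo-2-(bromomethyl)benzene
Product: 6 pinacol boronate 2-[2-bromo-4,6-bis(benzyloxy)benzyl]-4,4,5,5-tetramethyl-1,3,2-dioxaborolane
Conditions: B2pin2, CuI (10 mol %), PPh3 (13 mol %), LiOMe, DMF, 20 °C
Reagents that add atoms: bis(pinacolato)diboron CC1(C)OB(OC1(C)C)B1OC(C)(C)C(C)(C)O1
Why: CuI-catalysed borylation of alkyl halides by a boryl copper species formed from B2pin2 and LiOMe takes the benzylic bromide at room temperature, where the aryl bromide should not react.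

Step 6
Reactants: 6 pinacol [2-bromo-4,6-bis(benzyloxy)benzyl]boronate
Product: 7 diethanolamine boronate 2-[2-bromo-4,6-bis(benzyloxy)benzyl]-1,3,6,2-dioxazaborocane
Conditions: diethanolamine, Et2O, 20 °C; precipitate filtered
Reagents that add atoms: diethanolamine OCCNCCO
Why: Transesterification with diethanolamine is driven by N→B coordination and by precipitation of the tetracoordinate adduct, which frees boron from the otherwise hard-to-exchange pinacol.

Step 7
Reactants: 7 diethanolamine [2-bromo-4,6-bis(benzyloxy)benzyl]boronate; 8 (1S,2S)-1,2-dicyclohexylethane-1,2-diol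
Product: 9 chiral benzylboronate (4S,5S)-2-[2-bromo-4,6-bis(benzyloxy)benzyl]-4,5-dicyclohexyl-1,3,2-dioxaborolane
Conditions: 8, Et2O / 1 M aq. HCl, 0 → 20 °C
Reagents that add atoms: none
Why: Protonation of the amine releases the boronic acid at the interface, where the lipophilic diol captures it as the stable five-membered ester (boronic ester exchange) before the benzylic C–B bond can be protonated.

Step 8
Reactants: 9 (4S,5S)-2-[2-bromo-4,6-bis(benzyloxy)benzyl]-4,5-dicyclohexyl-1,3,2-dioxaborolane; 10 dichloromethane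
Product: 11 alpha-chloro boronate (4S,5S)-2-[(1R)-2-[2-bromo-4,6-bis(benzyloxy)phenyl]-1-chloroethyl]-4,5-dicyclohexyl-1,3,2-dioxaborolane
Conditions: 10, n-BuLi, THF, −100 °C; then 9; ZnCl2, −100 → 20 °C; used crude
Reagents that add atoms: none
Why: In this Matteson homologation LiCHCl2 adds to boron and ZnCl2 promotes 1,2-migration of the benzyl group with loss of the chloride selected by the (S,S)-diol, which should set the (1R)-chloride.

Step 9
Reactants: 11 (1R)-alpha-chloro boronate
Product: 12 alpha-allyloxy boronate (4S,5S)-2-[(1S)-1-(allyloxy)-2-[2-bromo-4,6-bis(benzyloxy)phenyl]ethyl]-4,5-dicyclohexyl-1,3,2-dioxaborolane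
Conditions: allyl alcohol, n-BuLi, THF, 0 °C; then 11, THF/DMSO, 20 °C
Reagents that add atoms: allyl alcohol C=CCO
Why: The lithium alkoxide adds to boron and then migrates to carbon with expulsion of chloride (Matteson substitution), inverting the centre to the (1S)-ether that becomes C3 with its oxygen already protected.

Step 10
Reactants: 13 5-bromo-1,2,3-trimethoxybenzene
Product: 14 triol 5-bromobenzene-1,2,3-triol
Conditions: BBr3, CH2Cl2, −78 → 20 °C; then H2O
Reagents that add atoms: none
Why: BBr3 demethylation proceeds by bromide attack on the methyl groups of the boron-complexed ethers and does not touch the aryl bromide.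

Step 11
Reactants: 14 5-bromobenzene-1,2,3-triol
Product: 15 aryl bromide 5-bromo-1,2,3-tris(benzyloxy)benzene
Conditions: BnBr, K2CO3, DMF, 60 °C, argon
Reagents that add atoms: benzyl bromide BrCc1ccccc1
Why: Williamson benzylation of the three phenols works under carbonate base provided air is excluded, since the pyrogallol anions oxidise readily.

Step 12
Reactants: 15 5-bromo-1,2,3-tris(benzyloxy)benzene
Product: 16 Grignard reagent 3,4,5-tris(benzyloxy)phenylmagnesium bromide
Conditions: Mg turnings, cat. 1,2-dibromoethane, THF, 20 → 65 °C; titrated solution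
Reagents that add atoms: magnesium [Mg]
Why: Oxidative insertion of magnesium into the aryl bromide (Grignard formation) is unproblematic because benzyl aryl ethers are inert to the reagent.

Step 13
Reactants: 12 (1S)-alpha-allyloxy boronate; 10 dichloromethane; 16 3,4,5-tris(benzyloxy)phenylmagnesium bromide
Product: 18 (4S,5S)-2-[(1R,2R)-2-(allyloxy)-3-[2-bromo-4,6-bis(benzyloxy)phenyl]-1-[3,4,5-tris(benzyloxy)phenyl]propyl]-4,5-dicyclohexyl-1,3,2-dioxaborolane, via alpha-chloro boronate 17 (not isolated)
Conditions: 10, n-BuLi, THF, −100 °C; then 12; ZnCl2, −100 → 20 °C; then 16 (excess over ZnCl2), THF, −78 → 20 °C; aq. NH4Cl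
Reagents that add atoms: none
Why: (Dichloromethyl)lithium adds to boron of 12 to give a tetracoordinate ate complex, and on warming with ZnCl2 the C3 carbon migrates from boron to the CHCl2 carbon with retention while the (S,S)-diol selects which diastereotopic chloride leaves, so the (1R)-chloride 17 forms and C3–C2 is made. Grignard reagent 16 then adds to boron of 17 and the aryl group migrates anti to the remaining chloride, forming C2–C1' with inversion at C2. The closest known reaction type is the Matteson homologation of alpha-alkoxy boronic esters of C2-symmetric diols followed by Grignard substitution of the alpha-chloride, used here with an aryl nucleophile. No ring is closed; the new stereocentre C2 is set by the diol on boron (reagent control, independent of C3), and C3 is carried through unchanged because it migrates with retention. The step needs carbon migration to outrun beta-elimination of boron with the allyloxy group and chloride-induced epimerisation of 17: the poor leaving ability of the ether oxygen, cold formation of the ate complexes and ZnCl2 as chloride scavenger should secure this, and the ring A aryl bromide is safe because no free alkyllithium remains and the Grignard reagent does not exchange with it. Because chlorine at C3 was replaced by oxygen, whereas chlorine at C2 is replaced by carbon and boron at C2 later by oxygen, one director gives the threo (1R,2R) arrangement that a retentive ring closure turns into 2,3-cis.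

Step 14
Reactants: 18 (1R,2R)-benzylic boronate
Product: 19 bromo alcohol (1R,2R)-2-(allyloxy)-3-[2-bromo-4,6-bis(benzyloxy)phenyl]-1-[3,4,5-tris(benzyloxy)phenyl]propan-1-ol
Conditions: H2O2 (30 % aq.), NaOH, THF/H2O, 0 → 20 °C
Reagents that add atoms: hydrogen peroxide OO
Why: Hydroperoxide adds to boron and the benzylic carbon migrates from boron to oxygen with retention (boronate oxidation), giving the (1R)-alcohol and releasing the diol for recovery.

Step 15
Reactants: 19 (1R,2R)-bromo alcohol
Product: 20 flavan (2R,3R)-3-(allyloxy)-5,7-bis(benzyloxy)-2-[3,4,5-tris(benzyloxy)phenyl]chromane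
Conditions: CuI (10 mol %), 1,10-phenanthroline (20 mol %), Cs2CO3, toluene, 110 °C, argon
Reagents that add atoms: none
Why: Intramolecular Ullmann-type C–O coupling of the caesium alkoxide with the aryl bromide closes the six-membered ring C at O1–C8a, and since the C2–O bond is never broken the threo alcohol gives the 2,3-cis flavan with both centres retained.

Step 16
Reactants: 20 (2R,3R)-3-O-allyl flavan
Product: 22 (2R,3R)-5,7-bis(benzyloxy)-2-[3,4,5-tris(benzyloxy)phenyl]chroman-3-ol, via prop-1-enyl ether 21 (not isolated)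
Conditions: [Ir(cod)(PMePh2)2]PF6 (2 mol %, activated with H2), THF, 20 °C; then 1 M aq. HCl, acetone, 20 °C
Reagents that add atoms: none
Why: Iridium hydride isomerisation of the allyl ether to the enol ether followed by mild acid hydrolysis unmasks O3 without any oxidant, so C4 of the electron-rich flavan and the benzyl ethers are not put at risk.

Step 17
Reactants: 22 (2R,3R)-flavan-3-ol; 23 4-(benzyloxy)benzoic acid
Product: 24 ester (2R,3R)-5,7-bis(benzyloxy)-2-[3,4,5-tris(benzyloxy)phenyl]chroman-3-yl 4-(benzyloxy)benzoate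
Conditions: 23, EDC·HCl, DMAP, CH2Cl2, 20 °C
Reagents that add atoms: none
Why: Steglich esterification through the O-acylisourea and the acylpyridinium ion acylates the axial 3-hydroxyl, the only free nucleophile in the molecule, without touching C2 or C3.

Step 18
Reactants: 24 hexabenzyl ester
Product: 25 epigallocatechin 3-O-(4-hydroxybenzoate), (2R,3R)-5,7-dihydroxy-2-(3,4,5-trihydroxyphenyl)chroman-3-yl 4-hydroxybenzoate
Conditions: H2 (1 atm), Pd(OH)2/C, THF/MeOH, 20 °C; filtration and evaporation under argon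
Reagents that add atoms: none
Why: Catalytic hydrogenolysis cleaves the six benzyl aryl ethers under conditions in which the secondary alkyl benzoate and the C2–O1 bond of the chroman should persist.

**Compound list**

1 | 5-bromobenzene-1,3-diol | Oc1cc(O)cc(Br)c1 | starting material
2 | 1-bromo-3,5-bis(benzyloxy)benzene | Brc1cc(OCc2ccccc2)cc(OCc2ccccc2)c1 | intermediate
3 | 2-bromo-4,6-bis(benzyloxy)benzaldehyde | O=Cc1c(Br)cc(OCc2ccccc2)cc1OCc1ccccc1 | intermediate
4 | [2-bromo-4,6-bis(benzyloxy)phenyl]methanol | OCc1c(Br)cc(OCc2ccccc2)cc1OCc1ccccc1 | intermediate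
5 | 1,5-bis(benzyloxy)-3-bromo-2-(bromomethyl)benzene | BrCc1c(Br)cc(OCc2ccccc2)cc1OCc1ccccc1 | intermediate
6 | 2-[2-bromo-4,6-bis(benzyloxy)benzyl]-4,4,5,5-tetramethyl-1,3,2-dioxaborolane | CC1(C)OB(Cc2c(Br)cc(OCc3ccccc3)cc2OCc2ccccc2)OC1(C)C | intermediate
7 | 2-[2-bromo-4,6-bis(benzyloxy)benzyl]-1,3,6,2-dioxazaborocane (N→B bond not drawn) | Brc1cc(OCc2ccccc2)cc(OCc2ccccc2)c1CB1OCCNCCO1 | intermediate
8 | (1S,2S)-1,2-dicyclohexylethane-1,2-diol | O[C@@H](C1CCCCC1)[C@H](C1CCCCC1)O | starting material
9 | (4S,5S)-2-[2-bromo-4,6-bis(benzyloxy)benzyl]-4,5-dicyclohexyl-1,3,2-dioxaborolane | Brc1cc(OCc2ccccc2)cc(OCc2ccccc2)c1CB1O[C@@H](C2CCCCC2)[C@H](C2CCCCC2)O1 | intermediate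
10 | dichloromethane | ClCCl | starting material
11 | (4S,5S)-2-[(1R)-2-[2-bromo-4,6-bis(benzyloxy)phenyl]-1-chloroethyl]-4,5-dicyclohexyl-1,3,2-dioxaborolane | Brc1cc(OCc2ccccc2)cc(OCc2ccccc2)c1C[C@H](Cl)B1O[C@@H](C2CCCCC2)[C@H](C2CCCCC2)O1 | intermediate
12 | (4S,5S)-2-[(1S)-1-(allyloxy)-2-[2-bromo-4,6-bis(benzyloxy)phenyl]ethyl]-4,5-dicyclohexyl-1,3,2-dioxaborolane | Brc1cc(OCc2ccccc2)cc(OCc2ccccc2)c1C[C@@H](OCC=C)B1O[C@@H](C2CCCCC2)[C@H](C2CCCCC2)O1 | intermediate
13 | 5-bromo-1,2,3-trimethoxybenzene | COc1cc(Br)cc(OC)c1OC | starting material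
14 | 5-bromobenzene-1,2,3-triol | Oc1cc(Br)cc(O)c1O | intermediate
15 | 5-bromo-1,2,3-tris(benzyloxy)benzene | Brc1cc(OCc2ccccc2)c(OCc2ccccc2)c(OCc2ccccc2)c1 | intermediate
16 | 3,4,5-tris(benzyloxy)phenylmagnesium bromide | Br[Mg]c1cc(OCc2ccccc2)c(OCc2ccccc2)c(OCc2ccccc2)c1 | intermediate
17 | (4S,5S)-2-[(1R,2R)-2-(allyloxy)-3-[2-bromo-4,6-bis(benzyloxy)phenyl]-1-chloropropyl]-4,5-dicyclohexyl-1,3,2-dioxaborolane | Brc1cc(OCc2ccccc2)cc(OCc2ccccc2)c1C[C@@H](OCC=C)[C@H](Cl)B1O[C@@H](C2CCCCC2)[C@H](C2CCCCC2)O1 | intermediate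
18 | (4S,5S)-2-[(1R,2R)-2-(allyloxy)-3-[2-bromo-4,6-bis(benzyloxy)phenyl]-1-[3,4,5-tris(benzyloxy)phenyl]propyl]-4,5-dicyclohexyl-1,3,2-dioxaborolane | Brc1cc(OCc2ccccc2)cc(OCc2ccccc2)c1C[C@@H](OCC=C)[C@H](B1O[C@@H](C2CCCCC2)[C@H](C2CCCCC2)O1)c1cc(OCc2ccccc2)c(OCc2ccccc2)c(OCc2ccccc2)c1 | intermediate
19 | (1R,2R)-2-(allyloxy)-3-[2-bromo-4,6-bis(benzyloxy)phenyl]-1-[3,4,5-tris(benzyloxy)phenyl]propan-1-ol | Brc1cc(OCc2ccccc2)cc(OCc2ccccc2)c1C[C@@H](OCC=C)[C@H](O)c1cc(OCc2ccccc2)c(OCc2ccccc2)c(OCc2ccccc2)c1 | intermediate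
20 | (2R,3R)-3-(allyloxy)-5,7-bis(benzyloxy)-2-[3,4,5-tris(benzyloxy)phenyl]chromane | C=CCO[C@@H]1Cc2c(OCc3ccccc3)cc(OCc3ccccc3)cc2O[C@@H]1c1cc(OCc2ccccc2)c(OCc2ccccc2)c(OCc2ccccc2)c1 | intermediate
21 | (2R,3R)-5,7-bis(benzyloxy)-3-[(E)-prop-1-enyloxy]-2-[3,4,5-tris(benzyloxy)phenyl]chromane | C/C=C/O[C@@H]1Cc2c(OCc3ccccc3)cc(OCc3ccccc3)cc2O[C@@H]1c1cc(OCc2ccccc2)c(OCc2ccccc2)c(OCc2ccccc2)c1 | intermediate
22 | (2R,3R)-5,7-bis(benzyloxy)-2-[3,4,5-tris(benzyloxy)phenyl]chroman-3-ol | O[C@@H]1Cc2c(OCc3ccccc3)cc(OCc3ccccc3)cc2O[C@@H]1c1cc(OCc2ccccc2)c(OCc2ccccc2)c(OCc2ccccc2)c1 | intermediate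
23 | 4-(benzyloxy)benzoic acid | O=C(O)c1ccc(OCc2ccccc2)cc1 | starting material
24 | (2R,3R)-5,7-bis(benzyloxy)-2-[3,4,5-tris(benzyloxy)phenyl]chroman-3-yl 4-(benzyloxy)benzoate | O=C(O[C@@H]1Cc2c(OCc3ccccc3)cc(OCc3ccccc3)cc2O[C@@H]1c1cc(OCc2ccccc2)c(OCc2ccccc2)c(OCc2ccccc2)c1)c1ccc(OCc2ccccc2)cc1 | intermediate
25 | epigallocatechin 3-O-(4-hydroxybenzoate), (2R,3R)-5,7-dihydroxy-2-(3,4,5-trihydroxyphenyl)chroman-3-yl 4-hydroxybenzoate | O=C(O[C@@H]1Cc2c(O)cc(O)cc2O[C@@H]1c1cc(O)c(O)c(O)c1)c1ccc(O)cc1 | target

**Step count**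

Total: 18 steps. Longest linear sequence: 15 steps (steps 1–9 and 13–18, from 1 to 25); the ring B branch (steps 10–12) joins at step 13.

**Steps most likely to fail**

Step 13. The aryl transfer may lose out to other pathways. The Grignard reagent may be diverted to a less reactive arylzinc species by ZnCl2, the aryl ate complex may shed boron together with the beta-allyloxy group, or chloride exchange at C2 may erode the configuration before the aryl group migrates. The fallback sets out from 12 and gives up reagent control at C2 for chelate control. The homologation is run as before to chloride 17, which is then oxidised in the flask (H2O2, aq. NaOH/NaHCO3, 0 °C). Oxidation of the C–B bond of an alpha-chloro boronic ester gives, after loss of chloride, the aldehyde (2R)-2-(allyloxy)-3-[2-bromo-4,6-bis(benzyloxy)phenyl]propanal F1. F1 is precomplexed with MgBr2·OEt2 in CH2Cl2 at −78 °C and treated with 16. Magnesium bridging the aldehyde and allyloxy oxygens (Cram chelate) should direct the aryl group to the face bearing the small hydrogen substituent, giving the syn alcohol. That alcohol is 19, where the route is rejoined; steps 13 and 14 are replaced.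

Step 15. The coupling may stall at the hindered secondary benzylic alkoxide, so that hydrodebromination of ring A or dehydrogenation of the carbinol to the aryl ketone takes over at 110 °C. The fallback sets out from 19 and moves the closure from O1–C8a to O1–C2 with inversion, after the carbinol has been inverted first.
- Oxidation with Dess–Martin periodinane (CH2Cl2, 20 °C) gives the ketone (2R)-2-(allyloxy)-3-[2-bromo-4,6-bis(benzyloxy)phenyl]-1-[3,4,5-tris(benzyloxy)phenyl]propan-1-one F2.
- Reduction with Zn(BH4)2 (Et2O, −20 °C), with zinc chelated between the carbonyl and allyloxy oxygens, should give the anti alcohol (1S,2R)-2-(allyloxy)-3-[2-bromo-4,6-bis(benzyloxy)phenyl]-1-[3,4,5-tris(benzyloxy)phenyl]propan-1-ol F3.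
- Miyaura borylation of the aryl bromide (B2pin2, Pd(dppf)Cl2, KOAc, dioxane, 90 °C) gives the aryl pinacol boronate F4.
- Oxidation with NaBO3·4H2O (THF/H2O, 20 °C) gives the phenol 2-[(2R,3S)-2-(allyloxy)-3-hydroxy-3-[3,4,5-tris(benzyloxy)phenyl]propyl]-3,5-bis(benzyloxy)phenol F5.
- Intramolecular Mitsunobu etherification (PPh3, DIAD, THF, 0 °C) closes ring C with inversion at C2 and returns to the route at 20.

Step 5. The electron-rich benzylic bromide 5 may be consumed by methoxide or by the solvent, or may homocouple, before the boryl copper species reaches it. The fallback sets out from 3 and avoids any benzylic halide. Condensation with 4-methylbenzenesulfonohydrazide (MeOH, 20 °C) gives the N-tosylhydrazone N'-[(E)-[2-bromo-4,6-bis(benzyloxy)phenyl]methylidene]-4-methylbenzenesulfonohydrazide F6. Heating F6 with B2pin2 and NaOMe in toluene/MeOH at 110 °C should give 6 by Bamford–Stevens formation of the aryldiazomethane, insertion into the B–B bond and protodeboronation of one boryl group. The route is rejoined at 6; steps 3–5 are replaced and the aryl bromide is not exposed to any metal catalyst.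

Further compounds
F1 | step 13 | (2R)-2-(allyloxy)-3-[2-bromo-4,6-bis(benzyloxy)phenyl]propanal | Brc1cc(OCc2ccccc2)cc(OCc2ccccc2)c1C[C@@H](OCC=C)C=O
F2 | step 15 | (2R)-2-(allyloxy)-3-[2-bromo-4,6-bis(benzyloxy)phenyl]-1-[3,4,5-tris(benzyloxy)phenyl]propan-1-one | Brc1cc(OCc2ccccc2)cc(OCc2ccccc2)c1C[C@@H](OCC=C)C(=O)c1cc(OCc2ccccc2)c(OCc2ccccc2)c(OCc2ccccc2)c1
F3 | step 15 | (1S,2R)-2-(allyloxy)-3-[2-bromo-4,6-bis(benzyloxy)phenyl]-1-[3,4,5-tris(benzyloxy)phenyl]propan-1-ol | Brc1cc(OCc2ccccc2)cc(OCc2ccccc2)c1C[C@@H](OCC=C)[C@@H](O)c1cc(OCc2ccccc2)c(OCc2ccccc2)c(OCc2ccccc2)c1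
F4 | step 15 | (1S,2R)-2-(allyloxy)-3-[2,4-bis(benzyloxy)-6-(4,4,5,5-tetramethyl-1,3,2-dioxaborolan-2-yl)phenyl]-1-[3,4,5-tris(benzyloxy)phenyl]propan-1-ol | CC1(C)OB(OC1(C)C)c1cc(OCc2ccccc2)cc(OCc2ccccc2)c1C[C@@H](OCC=C)[C@@H](O)c1cc(OCc2ccccc2)c(OCc2ccccc2)c(OCc2ccccc2)c1
F5 | step 15 | 2-[(2R,3S)-2-(allyloxy)-3-hydroxy-3-[3,4,5-tris(benzyloxy)phenyl]propyl]-3,5-bis(benzyloxy)phenol | Oc1cc(OCc2ccccc2)cc(OCc2ccccc2)c1C[C@@H](OCC=C)[C@@H](O)c1cc(OCc2ccccc2)c(OCc2ccccc2)c(OCc2ccccc2)c1
F6 | step 5 | N'-[(E)-[2-bromo-4,6-bis(benzyloxy)phenyl]methylidene]-4-methylbenzenesulfonohydrazide | Cc1ccc(cc1)S(=O)(=O)N/N=C/c1c(Br)cc(OCc2ccccc2)cc1OCc1ccccc1
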